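## Analysis of the target

Cryptomerin A (27) is a biflavonoid with no stereocentre. An acacetin unit (5,7-dihydroxy-2-(4-methoxyphenyl)chromen-4-one, rings A, C and B) and an apigenin unit are joined by one diaryl ether oxygen. That oxygen links C6 of ring A of the acacetin unit to the para carbon (C4') of ring B of the apigenin unit, so this para-phenylene ring is the bridge. Because nothing is chiral, every selectivity question is regiochemical: which oxygen carries which group, and where ring A is acylated. The sensitive functions are four phenols (two chelated to a C4 carbonyl), one aryl methyl ether that must survive the unmasking of the other oxygens, and two pyranones that open in hot alkali. A 5-hydroxy-6-oxyflavone can also isomerise to its 8-oxy isomer in hot mineral acid (Wessely–Moser rearrangement). The difficulty sits in ring A of the acacetin unit: four of its six carbons bear oxygen (C5, C6, C7, C8a), and the C6–O–aryl bond lies between the oxygens at C5 and C7, where copper-mediated or SNAr etherification of a 2,6-dioxygenated phenol is sluggish. The strategy rests on the fact that C6 is para to C8a and flanked by C5 and C7. Without its C4a acyl group, ring A is a 3,5-dialkoxy-4-aryloxyphenol with a mirror plane through C6 and C8a, which is the pattern a squarate-derived 4-alkenyl-4-oxycyclobutenone gives on ring expansion, with the para ether oxygen attached while its carbon is still tetrahedral.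

## Retrosynthetic reasoning

**27 to 26.** The four phenolic hydrogens of 27 are traced back to four isopropyl groups in 26. Isopropyl is used on every masked phenol because a boron trihalide Lewis acid cleaves secondary alkyl aryl ethers at or below 0 °C. The single methyl ether on ring B of the acacetin unit is primary and not peri to a carbonyl, so it should stay. The forward step uses neither alkali nor hot acid, the two conditions that endanger the pyranones and the 5,6,7-pattern.

**26 to 21 and 23.** The pyranone of the apigenin unit is opened at O1–C2 and cut at C2–C3. This leads through diketone 25 to acid 21 (used as its chloride 24) and the o-hydroxyacetophenone 23, which is 22 with two hydroxyls etherified. The cut is placed here because it leaves a one-step fragment (23) and puts a carboxyl group on the bridging ring, which is the group the arylating agent made from 7 brings in. The forward reaction is C-acylation of the ketone enolate of 23 and acid-catalysed ring closure.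

**21 to 17 and 18.** The same two bonds are cut in the pyranone of the acacetin unit: 21 comes from ester 20, 20 from diketone 19, and 19 from acetophenone 17 and aroyl chloride 18. In the forward direction this pyranone is closed first. The free phenol of 17 is consumed in doing so, and the methyl ester is carried as a spectator until it is needed.

**17 to 14.** The bond between C4a and the acetyl carbon is cut. The two positions ortho to the hydroxyl of 14 are identical by symmetry, so acylation cannot give an 8-aryloxy isomer. The forward step is ortho C-acylation of a phloroglucinol-type phenol.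

**14 to 11 (the key disconnection).** Ring A is opened between the hydroxyl-bearing carbon (future C8a) and the neighbouring CH (future C4a, or C8 by symmetry). This gives dienylketene 12, which is the open form of cyclobutenone 11. Only this cut traces all four oxygens of ring A to non-aromatic precursors and places the crowded aryl ether on an sp3 carbon. The forward reaction must open the four-membered ring with the alkenyl group turned toward the ketene and then close the six-membered ring before anything else happens.

**11 to 6 and 10.** The aryl–oxygen bond at the quaternary carbon is cut. Forward, the tertiary alkoxide of 6 is arylated by diaryliodonium salt 10, made from 7 and 8, which should transfer only its electron-poor benzoate ring.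

**6 to 3 and 4; 3 to 1.** The bond between the carbinol carbon and the alkoxyvinyl group is cut, giving semisquarate 3 and the lithium reagent 5 derived from 4. Semisquarate 3 comes from 1 by loss of one alkoxy group through reduction and transposition. Both ring alkoxy groups are isopropyl, so 14 is symmetrical and the later deprotection is uniform.

## Alternatives that were turned down

**Alternative 1:** The bridging para-phenylene ring is taken apart at C3'–C4' and C5'–C6'.
- Forward key step: the terminal aryl ethynyl ether A2 adds as an electron-rich dienophile across C3 and C6 of methyl coumalate A3, and the bridged lactone aromatises by decarboxylative cycloreversion to the para-aryloxybenzoate A1.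
- For it: polarity fixes the regiochemistry, since the nucleophilic terminal alkyne carbon bonds to C6 of the pyranone and only the para isomer can form. The crowded oxygen is bonded to an sp carbon before the arene exists, and this is done on a stable phenoxide. On that point it is safer than the chosen plan, which arylates a fragile alkoxide.
- Against it: the key step builds the one ring of 27 that can be bought as a para-substituted benzoate. Ring A of the acacetin unit must still come from a gallate-type aromatic whose middle oxygen has to be distinguished from its neighbours. A1 lacks the C8a oxygen, which must be made from the masked formyl group by acetal cleavage and Dakin or Baeyer–Villiger oxidation. A 2,6-disubstituted aryl ynol ether is also prone to hydration and oligomerisation at cycloaddition temperatures.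
- Comparison: A1 reaches only a formyl-masked benzyl analogue of 14, after more steps. The chosen route assembles ring A with all four oxygens, including the free hydroxyl needed for acylation, in four steps from 1.

**Alternative 2:** Ring C of the acacetin unit is disconnected last, at C4a–C4, C4–C3 and O1–C2.
- Forward key step: the ortho-iodophenol A5, one inserted carbonyl carbon and 4-ethynylanisole A6 combine under palladium catalysis in a secondary amine (carbonylative Sonogashira coupling, then 6-endo oxa-Michael closure) to give A4.
- For it: it is convergent at the end, avoids C-acetylation, strong base and acid cyclodehydration, and its benzyl ethers could be removed by neutral hydrogenolysis with no risk to the methyl ether. On end-game mildness it is stronger than the chosen route.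
- Against it: A5 already contains the tetraoxygenated ring A and the crowded diaryl ether, so the plan does not address the main problem. The 5-exo closure to an aurone competes, oxidative addition into an electron-rich iodophenol flanked by two substituents is slow, and the carbonylation must be run on a large, poorly soluble flavone.
- Comparison: it changes only how a pyranone is closed, whereas the chosen strategy supplies ring A itself. The same annulation is kept as the fallback for step 6.

**Alternative 3:** Ring C of the acacetin unit is cut at O1–C8a.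
- Forward key step: the enolate oxygen of bromo diketone A8 displaces the bromide ortho to the aroyl carbonyl (addition–elimination with a carbonate base, with monovalent copper catalysis if needed) to give A7.
- For it: no phenol is needed at C8a, so there is no question of which hydroxyl closes the ring and no ortho-hydroxy-directed acylation. Ring A needs only three oxygens plus bromine, and A7 is the benzyl analogue of 20. On unambiguous ring closure it is at least as strong as the chosen route.
- Against it: the bromide sits on a ring with three donor oxygens and is activated by a single ortho carbonyl, so the displacement will probably need copper and heat. The acyl chain must be introduced between bromine and a benzyloxy group. The crowded C6–O–aryl bond still has to be made on a 2,6-disubstituted phenol.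
- Comparison: the chosen route obtains the C8a oxygen from the ketene carbonyl at no cost and forms the crowded ether before the ring is aromatic, which alternative 3 leaves to classical etherification.

Key step: step 5

Remark on the chemistry: 27 is achiral. Compounds 2, 6 and 11 each carry one stereocentre, are made as racemates, and lose it in steps 1 and 5. Isopropyl vinyl ether (4) is assumed to undergo alpha-lithiation as the lower alkyl vinyl ethers do.

## Route

Step 1
Reactants: 1 diisopropyl squarate
Product: 3 3-isopropoxycyclobut-3-ene-1,2-dione, via hydroxycyclobutenone 2 (not isolated)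
Conditions: LiAlH(OtBu)3, THF, −78 to −20 °C; then conc. HCl, CH2Cl2, rt
Reagents that add atoms: water, O
Why: The hindered hydride should reduce one of the two equivalent vinylogous ester carbonyls once; acid then ionises the carbinol, water adds at the alkoxy-bearing end of the allyl cation and isopropanol is lost (mono-reduction of a squarate ester followed by dehydrative 1,3-carbonyl transposition).

Step 2
Reactants: 3 3-isopropoxycyclobut-3-ene-1,2-dione; 4 isopropyl vinyl ether
Product: 6 rac-4-hydroxy-3-isopropoxy-4-(1-isopropoxyvinyl)cyclobut-2-en-1-one, via (1-isopropoxyvinyl)lithium 5 (not isolated)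
Conditions: 4 (1.5 equiv), t-BuLi (1.2 equiv), THF, −78 to 0 °C; then added to 3, THF, −78 °C; sat. aq. NH4Cl, −78 °C; Et3N-deactivated silica
Reagents that add atoms: none
Why: Alpha-deprotonation of the vinyl ether gives the 1-alkoxyvinyllithium, a hard nucleophile that should add 1,2 to the ketone-like C2 carbonyl of 3 and not to C1, which is the carbonyl of a vinylogous ester (O–C3=C4–C1=O). The new carbinol centre is racemic and is erased in step 5.

Step 3
Reactants: 7 methyl 4-iodobenzoate; 8 1,3,5-trimethoxybenzene
Product: 10 [4-(methoxycarbonyl)phenyl](2,4,6-trimethoxyphenyl)iodonium tosylate, via hydroxy(tosyloxy)iodoarene 9 (not isolated)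
Conditions: mCPBA, TsOH·H2O, MeCN, 75 °C; then 8, 75 °C to rt; Et2O precipitation
Reagents that add atoms: p-toluenesulfonic acid monohydrate, Cc1ccc(S(=O)(=O)O)cc1.O
Why: Oxidation of the aryl iodide to trivalent iodine in the presence of the sulfonic acid gives 9, which is attacked by the very electron-rich arene 8 in an electrophilic aromatic substitution (one-pot diaryliodonium salt synthesis). The trimethoxyphenyl group is installed as the ligand that is not transferred later.

Step 4
Reactants: 6 rac-4-hydroxy-3-isopropoxy-4-(1-isopropoxyvinyl)cyclobut-2-en-1-one; 10 [4-(methoxycarbonyl)phenyl](2,4,6-trimethoxyphenyl)iodonium tosylate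
Product: 11 rac-methyl 4-{[2-isopropoxy-1-(1-isopropoxyvinyl)-4-oxocyclobut-2-en-1-yl]oxy}benzoate
Conditions: 10 (1.2 equiv), NaN(SiMe3)2 (1.05 equiv, slow addition), toluene/THF, −40 to 0 °C
Reagents that add atoms: none
Why: This is the metal-free O-arylation of a tertiary alkoxide by a diaryliodonium salt: the alkoxide displaces tosylate on iodine and ligand coupling at the ipso carbon of the electron-poor benzoate ring forms the aryl–O bond, while the electron-rich, doubly ortho-substituted trimethoxyphenyl group stays on iodine. The base is run into the mixture of 6 and 10 so that the alkoxide, of a type that is routinely trapped cold by methylating and silylating agents, is arylated as it forms.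

Step 5
Reactants: 11 rac-methyl 4-{[2-isopropoxy-1-(1-isopropoxyvinyl)-4-oxocyclobut-2-en-1-yl]oxy}benzoate
Product: 14 methyl 4-(4-hydroxy-2,6-diisopropoxyphenoxy)benzoate, via dienylketene 12 (not isolated), via cyclohexadienone 13 (not isolated)
Conditions: toluene (0.02 M, degassed, base-washed glassware), 110 °C, argon
Reagents that add atoms: none
Why: Heating should cleave the bond between the carbonyl carbon and the quaternary carbon in a conrotatory 4-pi electrocyclic opening to give vinylketene 12. The aryloxy oxygen is the donor on the quaternary carbon and should rotate outward, turning the 1-isopropoxyvinyl group inward, cis to the ketene; the opening is reversible, so a ketene of the wrong geometry can reclose and try again. Ketene 12 then undergoes a disrotatory 6-pi electrocyclisation in which the ketene carbon (future C8a) bonds to the vinyl CH2 (future C4a or, by symmetry, C8), closing the six-membered carbocycle as dienone 13, which tautomerises to phenol 14. The closest known reaction type is the Moore rearrangement of 4-alkenyl-4-hydroxy-, 4-alkoxy- and 4-silyloxycyclobutenones to hydroquinones and their monoethers; here the group on the quaternary oxygen is aryl. No stereocentre is formed, and the racemic quaternary centre of 11 becomes the planar C6. The step needs torquoselectivity, secured by the oxygen donor, and chemoselectivity over an aromatic Claisen shift of the allyl aryl ether unit, which should require a much higher temperature than the ring opening. High dilution and exclusion of acid and air keep the enol ether intact and stop the product phenol from capturing the ketene.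

Step 6
Reactants: 14 methyl 4-(4-hydroxy-2,6-diisopropoxyphenoxy)benzoate
Product: 17 methyl 4-(3-acetyl-4-hydroxy-2,6-diisopropoxyphenoxy)benzoate, via aryl acetate 15 (not isolated), via difluoroboron chelate 16 (not isolated)
Conditions: Ac2O, BF3·OEt2, CH2Cl2, 0 °C to rt; then MeOH/H2O, 50 °C
Reagents that add atoms: acetic anhydride, CC(=O)OC(C)=O
Why: O-acetylation followed by BF3-promoted Fries rearrangement (in effect a Friedel–Crafts acylation of a phloroglucinol-type ring) places the acetyl group ortho to the hydroxyl, where it is held as the six-membered chelate 16 until hydrolysis. The two free positions are equivalent, the chelate deactivates the ring toward a second acylation, and the benzoate ring is too electron-poor to react.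

Step 7
Reactants: 17 methyl 4-(3-acetyl-4-hydroxy-2,6-diisopropoxyphenoxy)benzoate; 18 4-methoxybenzoyl chloride
Product: 19 methyl 4-{4-hydroxy-2,6-diisopropoxy-3-[3-(4-methoxyphenyl)-3-oxopropanoyl]phenoxy}benzoate
Conditions: LiN(SiMe3)2 (3.2 equiv), THF, −78 °C; then 18 (1.05 equiv), −78 °C to rt; cold 1 M HCl
Reagents that add atoms: none
Why: The doubly deprotonated o-hydroxyacetophenone should be C-acylated by the aroyl chloride to the 1,3-diketone directly (the one-flask form of the Baker–Venkataraman sequence), the third equivalent of base taking up the acidic diketone proton. The remote methyl ester should not react with the hindered amide or the enolate at low temperature.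

Step 8
Reactants: 19 methyl 4-{4-hydroxy-2,6-diisopropoxy-3-[3-(4-methoxyphenyl)-3-oxopropanoyl]phenoxy}benzoate
Product: 20 methyl 4-{[5,7-diisopropoxy-2-(4-methoxyphenyl)-4-oxo-4H-chromen-6-yl]oxy}benzoate
Conditions: TsOH·H2O (cat.), toluene, 90 °C
Reagents that add atoms: none
Why: Acid-catalysed cyclodehydration: the only free phenol adds to the distal carbonyl and water is lost, closing the pyranone so that the aryl ether lies at C6. A sulfonic acid in toluene is used in place of hot mineral acid to spare the isopropyl ethers.

Step 9
Reactants: 20 methyl 4-{[5,7-diisopropoxy-2-(4-methoxyphenyl)-4-oxo-4H-chromen-6-yl]oxy}benzoate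
Product: 21 4-{[5,7-diisopropoxy-2-(4-methoxyphenyl)-4-oxo-4H-chromen-6-yl]oxy}benzoic acid
Conditions: LiOH·H2O, THF/MeOH/H2O, rt; then 1 M HCl, 0 °C
Reagents that add atoms: lithium hydroxide monohydrate, [Li+].[OH-].O
Why: Saponification of a methyl benzoate at room temperature. The fully etherified pyranone should open only in hot concentrated alkali, and the ethers are inert to base.

Step 10
Reactants: 22 2,4,6-trihydroxyacetophenone
Product: 23 1-(2-hydroxy-4,6-diisopropoxyphenyl)ethan-1-one
Conditions: 2-bromopropane (2.2 equiv), K2CO3, DMF, 50 °C
Reagents that add atoms: 2-bromopropane, CC(C)Br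
Why: Williamson etherification. After the para and one ortho hydroxyl are alkylated, the remaining ortho hydroxyl is hydrogen-bonded to the acetyl carbonyl and much less nucleophilic, so the reaction should stop at the diether.

Step 11
Reactants: 21 4-{[5,7-diisopropoxy-2-(4-methoxyphenyl)-4-oxo-4H-chromen-6-yl]oxy}benzoic acid; 23 1-(2-hydroxy-4,6-diisopropoxyphenyl)ethan-1-one
Product: 25 1-(2-hydroxy-4,6-diisopropoxyphenyl)-3-(4-{[5,7-diisopropoxy-2-(4-methoxyphenyl)-4-oxo-4H-chromen-6-yl]oxy}phenyl)propane-1,3-dione, via acid chloride 24 (not isolated)
Conditions: 21, (COCl)2, DMF (cat.), CH2Cl2, 0 °C to rt, evaporate; 23 (1.2 equiv), LiN(SiMe3)2 (3.6 equiv), THF, −78 °C, then 24 in THF, −78 °C to rt; cold 1 M HCl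
Reagents that add atoms: none
Why: Acid chloride formation under chloroiminium catalysis, then the same enolate C-aroylation as in step 7. The acid chloride is far more electrophilic than the pyranone of 24, so the dianion of 23 should react only at the acyl carbon.

Step 12
Reactants: 25 1-(2-hydroxy-4,6-diisopropoxyphenyl)-3-(4-{[5,7-diisopropoxy-2-(4-methoxyphenyl)-4-oxo-4H-chromen-6-yl]oxy}phenyl)propane-1,3-dione
Product: 26 6-[4-(5,7-diisopropoxy-4-oxo-4H-chromen-2-yl)phenoxy]-5,7-diisopropoxy-2-(4-methoxyphenyl)-4H-chromen-4-one
Conditions: TsOH·H2O (cat.), toluene, 90 °C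
Reagents that add atoms: none
Why: Acid-catalysed cyclodehydration as in step 8; the single free phenol of 25 closes the second pyranone.

Step 13
Reactants: 26 6-[4-(5,7-diisopropoxy-4-oxo-4H-chromen-2-yl)phenoxy]-5,7-diisopropoxy-2-(4-methoxyphenyl)-4H-chromen-4-one
Product: 27 cryptomerin A, 6-[4-(5,7-dihydroxy-4-oxo-4H-chromen-2-yl)phenoxy]-5,7-dihydroxy-2-(4-methoxyphenyl)-4H-chromen-4-one
Conditions: BCl3 (1 M in CH2Cl2, 12 equiv), CH2Cl2, −78 to 0 °C; MeOH quench, aqueous work-up
Reagents that add atoms: none
Why: Lewis-acid ether cleavage: BCl3 binds the ether oxygens (the two peri to a C4 carbonyl first, by chelation) and chloride removes the secondary alkyl groups as 2-chloropropane. The methyl ether (primary, not peri to a carbonyl) and the diaryl ether should survive at this temperature, and the cold aprotic conditions leave no path to Wessely–Moser isomerisation.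

## Compound list

1 | diisopropyl squarate (3,4-diisopropoxycyclobut-3-ene-1,2-dione) | CC(C)OC1=C(OC(C)C)C(=O)C1=O | starting material
2 | rac-4-hydroxy-2,3-diisopropoxycyclobut-2-en-1-one | CC(C)OC1=C(OC(C)C)C(O)C1=O | intermediate
3 | 3-isopropoxycyclobut-3-ene-1,2-dione (isopropyl semisquarate) | CC(C)OC1=CC(=O)C1=O | intermediate
4 | isopropyl vinyl ether | C=COC(C)C | starting material
5 | (1-isopropoxyvinyl)lithium | [Li]C(=C)OC(C)C | intermediate
6 | rac-4-hydroxy-3-isopropoxy-4-(1-isopropoxyvinyl)cyclobut-2-en-1-one | CC(C)OC(=C)C1(O)C(=O)C=C1OC(C)C | intermediate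
7 | methyl 4-iodobenzoate | COC(=O)c1ccc(I)cc1 | starting material
8 | 1,3,5-trimethoxybenzene | COc1cc(OC)cc(OC)c1 | starting material
9 | methyl 4-[hydroxy(tosyloxy)-λ3-iodanyl]benzoate | COC(=O)c1ccc(I(O)OS(=O)(=O)c2ccc(C)cc2)cc1 | intermediate
10 | [4-(methoxycarbonyl)phenyl](2,4,6-trimethoxyphenyl)iodonium tosylate | COC(=O)c1ccc([I+]c2c(OC)cc(OC)cc2OC)cc1.Cc1ccc(S(=O)(=O)[O-])cc1 | intermediate
11 | rac-methyl 4-{[2-isopropoxy-1-(1-isopropoxyvinyl)-4-oxocyclobut-2-en-1-yl]oxy}benzoate | COC(=O)c1ccc(OC2(C(=C)OC(C)C)C(=O)C=C2OC(C)C)cc1 | intermediate
12 | methyl 4-{[(3Z)-2,4-diisopropoxy-6-oxohexa-1,3,5-trien-3-yl]oxy}benzoate (dienylketene) | O=C=C/C(OC(C)C)=C(\C(=C)OC(C)C)Oc1ccc(C(=O)OC)cc1 | intermediate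
13 | methyl 4-[(2,6-diisopropoxy-4-oxocyclohexa-1,5-dien-1-yl)oxy]benzoate | COC(=O)c1ccc(OC2=C(OC(C)C)CC(=O)C=C2OC(C)C)cc1 | intermediate
14 | methyl 4-(4-hydroxy-2,6-diisopropoxyphenoxy)benzoate | COC(=O)c1ccc(Oc2c(OC(C)C)cc(O)cc2OC(C)C)cc1 | intermediate
15 | methyl 4-(4-acetoxy-2,6-diisopropoxyphenoxy)benzoate | COC(=O)c1ccc(Oc2c(OC(C)C)cc(OC(C)=O)cc2OC(C)C)cc1 | intermediate
16 | difluoroboron chelate of methyl 4-(3-acetyl-4-hydroxy-2,6-diisopropoxyphenoxy)benzoate | CC1=[O+][B-](F)(F)Oc2cc(OC(C)C)c(Oc3ccc(C(=O)OC)cc3)c(OC(C)C)c12 | intermediate
17 | methyl 4-(3-acetyl-4-hydroxy-2,6-diisopropoxyphenoxy)benzoate | COC(=O)c1ccc(Oc2c(OC(C)C)cc(O)c(C(C)=O)c2OC(C)C)cc1 | intermediate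
18 | 4-methoxybenzoyl chloride | COc1ccc(C(=O)Cl)cc1 | starting material
19 | methyl 4-{4-hydroxy-2,6-diisopropoxy-3-[3-(4-methoxyphenyl)-3-oxopropanoyl]phenoxy}benzoate | COC(=O)c1ccc(Oc2c(OC(C)C)cc(O)c(C(=O)CC(=O)c3ccc(OC)cc3)c2OC(C)C)cc1 | intermediate
20 | methyl 4-{[5,7-diisopropoxy-2-(4-methoxyphenyl)-4-oxo-4H-chromen-6-yl]oxy}benzoate | COC(=O)c1ccc(Oc2c(OC(C)C)cc3oc(-c4ccc(OC)cc4)cc(=O)c3c2OC(C)C)cc1 | intermediate
21 | 4-{[5,7-diisopropoxy-2-(4-methoxyphenyl)-4-oxo-4H-chromen-6-yl]oxy}benzoic acid | COc1ccc(-c2cc(=O)c3c(OC(C)C)c(Oc4ccc(C(=O)O)cc4)c(OC(C)C)cc3o2)cc1 | intermediate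
22 | 2,4,6-trihydroxyacetophenone | CC(=O)c1c(O)cc(O)cc1O | starting material
23 | 1-(2-hydroxy-4,6-diisopropoxyphenyl)ethan-1-one | CC(=O)c1c(O)cc(OC(C)C)cc1OC(C)C | intermediate
24 | 4-{[5,7-diisopropoxy-2-(4-methoxyphenyl)-4-oxo-4H-chromen-6-yl]oxy}benzoyl chloride | COc1ccc(-c2cc(=O)c3c(OC(C)C)c(Oc4ccc(C(=O)Cl)cc4)c(OC(C)C)cc3o2)cc1 | intermediate
25 | 1-(2-hydroxy-4,6-diisopropoxyphenyl)-3-(4-{[5,7-diisopropoxy-2-(4-methoxyphenyl)-4-oxo-4H-chromen-6-yl]oxy}phenyl)propane-1,3-dione | COc1ccc(-c2cc(=O)c3c(OC(C)C)c(Oc4ccc(C(=O)CC(=O)c5c(O)cc(OC(C)C)cc5OC(C)C)cc4)c(OC(C)C)cc3o2)cc1 | intermediate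
26 | 6-[4-(5,7-diisopropoxy-4-oxo-4H-chromen-2-yl)phenoxy]-5,7-diisopropoxy-2-(4-methoxyphenyl)-4H-chromen-4-one (tetra-O-isopropyl cryptomerin A) | COc1ccc(-c2cc(=O)c3c(OC(C)C)c(Oc4ccc(-c5cc(=O)c6c(OC(C)C)cc(OC(C)C)cc6o5)cc4)c(OC(C)C)cc3o2)cc1 | intermediate
27 | cryptomerin A | COc1ccc(-c2cc(=O)c3c(O)c(Oc4ccc(-c5cc(=O)c6c(O)cc(O)cc6o5)cc4)c(O)cc3o2)cc1 | target

## Step count and least certain steps

Total step count: 13. Longest linear sequence: 11 steps from 1 (steps 1, 2, 4, 5, 6, 7, 8, 9, 11, 12, 13). Steps 3 and 10 are one-step side branches.

**Step 4 (O-arylation of the carbinol), the least secure step.** The sodium alkoxide of 6 is a 4-oxidocyclobutenone. The oxyanion accelerates electrocyclic opening of the four-membered ring, so fragmentation of the alkoxide may outrun aryl transfer, and the amide base may also attack the iodonium salt. This risk lies before the key step and is the cost of attaching the crowded oxygen before aromatisation. The fallback sets out from 6 and returns at 14. Compound 6 itself is heated in toluene, the long-established ring expansion of the free carbinol, to give 2,6-diisopropoxybenzene-1,4-diol F1. Its unhindered, more acidic 4-hydroxyl is benzylated (BnBr, K2CO3, acetone, argon) to 4-(benzyloxy)-2,6-diisopropoxyphenol F2. The hindered phenoxide is arylated with 10 (KOtBu, THF), a reaction that tolerates two ortho substituents, to give methyl 4-[4-(benzyloxy)-2,6-diisopropoxyphenoxy]benzoate F3. Hydrogenolysis (H2, 10% Pd/C, EtOAc) then gives 14. The crowded ether is in that case made on the arene after all.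

**Step 5 (key step).** The benzoate-substituted aryloxy group is a weaker donor than hydroxy or alkoxy. Inward rotation of the oxygen may therefore compete, and the opening may need a temperature at which sigmatropic shifts of the allyl aryl ether unit or capture of the ketene by the phenolic product begin; traces of acid would also hydrolyse the enol ether. The fallback sets out from 6 and returns at 17 by way of 15. Compound 6 is silylated (t-BuMe2SiOTf, 2,6-lutidine, CH2Cl2, −78 °C) to rac-4-[(tert-butyldimethylsilyl)oxy]-3-isopropoxy-4-(1-isopropoxyvinyl)cyclobut-2-en-1-one F4. Its thermolysis, known for silyloxy groups at this position, gives 4-[(tert-butyldimethylsilyl)oxy]-3,5-diisopropoxyphenol F5. Acetylation (Ac2O, pyridine) gives 4-[(tert-butyldimethylsilyl)oxy]-3,5-diisopropoxyphenyl acetate F6. Desilylation (Bu4NF buffered with AcOH, THF, 0 °C) gives 4-hydroxy-3,5-diisopropoxyphenyl acetate F7. Arylation of F7 with 10 (K2CO3, MeCN) gives 15, which is treated with BF3·OEt2 as in step 6 to reach 17.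

**Step 6 (C-acetylation).** The Lewis acid may remove the isopropyl group next to the new acetyl group, assisted by the neighbouring carbonyl. That would create a second ortho hydroxyl and spoil the regiochemistry of the later pyranone closure. The fallback sets out from 14 and returns at 20. Iodination of 14 (N-iodosuccinimide, CH2Cl2, 0 °C) gives methyl 4-(4-hydroxy-3-iodo-2,6-diisopropoxyphenoxy)benzoate F8. Carbonylative annulation of F8 with 4-ethynylanisole A6 (PdCl2(PPh3)2, CO, Et2NH, 60 to 120 °C) closes the pyranone directly to 20, with no acetophenone or diketone.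

**Step 11 (acid chloride and enolate aroylation on the flavone acid).** The pyranone carbonyl or the isopropyl ethers may react with oxalyl chloride and the HCl it releases while the acid chloride is made, and the dianion of 23 may be O-acylated in place of C-acylation. The fallback sets out from 21 and 23 and returns at 25. Carbodiimide esterification (EDC·HCl, DMAP, CH2Cl2) gives 2-acetyl-3,5-diisopropoxyphenyl 4-{[5,7-diisopropoxy-2-(4-methoxyphenyl)-4-oxo-4H-chromen-6-yl]oxy}benzoate F9. The classical Baker–Venkataraman acyl shift (KOH, pyridine, 50 °C) then gives 25.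

## Further compounds

F1 | step 4 | 2,6-diisopropoxybenzene-1,4-diol | CC(C)Oc1cc(O)cc(OC(C)C)c1O
F2 | step 4 | 4-(benzyloxy)-2,6-diisopropoxyphenol | CC(C)Oc1cc(OCc2ccccc2)cc(OC(C)C)c1O
F3 | step 4 | methyl 4-[4-(benzyloxy)-2,6-diisopropoxyphenoxy]benzoate | COC(=O)c1ccc(Oc2c(OC(C)C)cc(OCc3ccccc3)cc2OC(C)C)cc1
F4 | step 5 | rac-4-[(tert-butyldimethylsilyl)oxy]-3-isopropoxy-4-(1-isopropoxyvinyl)cyclobut-2-en-1-one | CC(C)OC(=C)C1(O[Si](C)(C)C(C)(C)C)C(=O)C=C1OC(C)C
F5 | step 5 | 4-[(tert-butyldimethylsilyl)oxy]-3,5-diisopropoxyphenol | CC(C)Oc1cc(O)cc(OC(C)C)c1O[Si](C)(C)C(C)(C)C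
F6 | step 5 | 4-[(tert-butyldimethylsilyl)oxy]-3,5-diisopropoxyphenyl acetate | CC(=O)Oc1cc(OC(C)C)c(O[Si](C)(C)C(C)(C)C)c(OC(C)C)c1
F7 | step 5 | 4-hydroxy-3,5-diisopropoxyphenyl acetate | CC(=O)Oc1cc(OC(C)C)c(O)c(OC(C)C)c1
F8 | step 6 | methyl 4-(4-hydroxy-3-iodo-2,6-diisopropoxyphenoxy)benzoate | COC(=O)c1ccc(Oc2c(OC(C)C)cc(O)c(I)c2OC(C)C)cc1
F9 | step 11 | 2-acetyl-3,5-diisopropoxyphenyl 4-{[5,7-diisopropoxy-2-(4-methoxyphenyl)-4-oxo-4H-chromen-6-yl]oxy}benzoate | COc1ccc(-c2cc(=O)c3c(OC(C)C)c(Oc4ccc(C(=O)Oc5cc(OC(C)C)cc(OC(C)C)c5C(C)=O)cc4)c(OC(C)C)cc3o2)cc1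
A1 | alternative 1 | methyl 4-[2,6-bis(benzyloxy)-4-(1,3-dioxolan-2-yl)phenoxy]benzoate | COC(=O)c1ccc(Oc2c(OCc3ccccc3)cc(C3OCCO3)cc2OCc2ccccc2)cc1
A2 | alternative 1 | 2-[3,5-bis(benzyloxy)-4-(ethynyloxy)phenyl]-1,3-dioxolane | C#COc1c(OCc2ccccc2)cc(C2OCCO2)cc1OCc1ccccc1
A3 | alternative 1 | methyl coumalate (methyl 2-oxo-2H-pyran-5-carboxylate) | COC(=O)c1ccc(=O)oc1
A4 | alternative 2 | tetra-O-benzyl cryptomerin A | COc1ccc(-c2cc(=O)c3c(OCc4ccccc4)c(Oc4ccc(-c5cc(=O)c6c(OCc7ccccc7)cc(OCc7ccccc7)cc6o5)cc4)c(OCc4ccccc4)cc3o2)cc1
A5 | alternative 2 | 5,7-bis(benzyloxy)-2-{4-[2,6-bis(benzyloxy)-4-hydroxy-3-iodophenoxy]phenyl}-4H-chromen-4-one | Oc1cc(OCc2ccccc2)c(Oc2ccc(-c3cc(=O)c4c(OCc5ccccc5)cc(OCc5ccccc5)cc4o3)cc2)c(OCc2ccccc2)c1I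
A6 | alternative 2 | 4-ethynylanisole | COc1ccc(C#C)cc1
A7 | alternative 3 | methyl 4-{[5,7-bis(benzyloxy)-2-(4-methoxyphenyl)-4-oxo-4H-chromen-6-yl]oxy}benzoate | COC(=O)c1ccc(Oc2c(OCc3ccccc3)cc3oc(-c4ccc(OC)cc4)cc(=O)c3c2OCc2ccccc2)cc1
A8 | alternative 3 | methyl 4-{2,6-bis(benzyloxy)-4-bromo-3-[3-(4-methoxyphenyl)-3-oxopropanoyl]phenoxy}benzoate | COC(=O)c1ccc(Oc2c(OCc3ccccc3)cc(Br)c(C(=O)CC(=O)c3ccc(OC)cc3)c2OCc2ccccc2)cc1
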